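**What is asked.**

in all of them: solid electrophile 0.020 M; time 80 s

| flask | nucleophile | free base | remark |
|---|---|---|---|
| beta | 0.950 equiv | 2.00 equiv | everything together at the start |
| zeta | 0.950 equiv | 2.00 equiv (fed, over 1.0 min) | all else is in the flask from the start; the feed brings no volume worth counting |
| alpha | 0.950 equiv (fed, over 15 s) | 2.00 equiv | all else is in the flask from the start; the feed brings no volume worth counting |
| delta | 0.950 equiv (fed, over 1.0 min) | 2.00 equiv | all else is in the flask from the start; the feed brings no volume worth counting |

- the flask that comes out highest in amount of target, in percent of the solid electrophile charged, or "all alike" when all lie within 1.5 percentage points (beta / zeta / alpha / delta / all alike)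
- target at the end, in percent of the solid electrophile charged, beta
- target at the end, in percent of the solid electrophile charged, zeta
- target at the end, in percent of the solid electrophile charged, alpha
- target at the end, in percent of the solid electrophile charged, delta

- for a step with 2 of a species take k times the square, and two of it per event
- given per volume of solution although it is solid: solid electrophile
- at the start none of the solid electrophile is in solution
- run time (beta): 80 s

    acid set free + free base ⇌ salt of the base (K1 = 11300 /M, k1 = 70.5 /M/s)
    2 nucleophile → self-condensation product (k2 = 1.26 /M/s)
    nucleophile + acid set free ⇌ protonated nucleophile, settled at all times (K3 = 4.75 × 10⁵ /M)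
    solid electrophile ⇌ electrophile, rate k4*(cs4 - [electrophile]) while solid is left; crystals form when [electrophile] > cs4 (cs4 = 10 mM, k4 = 0.0940 /s)
    electrophile + nucleophile → acid set free + target (k5 = 2.19 /M/s)

**One step.** In a one-step world, electrophile meets nucleophile and gives target. I held electrophile at its solubility, 10 mM, a generous assumption. The step is then pseudo-first-order in nucleophile, with a half-life of 31.7 s. The nucleophile charge is 19.0 mM. The run lasts 2.53 half-lives, which gave 78.5 % target.

**Slow solid.** Then I let the solid dissolve. Its approach to solubility has a lifetime of 10.6 s, and I took that time off the run. The target fell to 74.2 %.

**Self-condensation.** Next I added the loss of nucleophile to itself. At the charge its first half-life is 20.9 s, shorter than the target step's. The number I carried is the break-even level: the [nucleophile] at which the two steps use nucleophile equally while electrophile stands at its solubility 8.69 mM. The charge lies above it. I let self-condensation act by itself for the dissolving lifetime, and I reckoned nucleophile down to 12.6 mM. After that, the target came to 32.9 %.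

**Acid capture.** In beta at the start, the acid set free favours nucleophile over free base, 9000 against 450. So I counted two nucleophile per target. That left 22.8 % for beta, and I put zeta beside it, with its nucleophile charged at the start as in beta.

**Slow feed.** In delta, still counting two nucleophile per target, I balanced feed and consumption at 5.49 mM, below break-even. Over the feed that gave me 36.1 % target. Alpha's feed is shorter than delta's, so I placed it between beta and delta.

**The forecast.** It chose delta, with 23.5 % for beta, 22.8 % for zeta, 28.5 % for alpha and 32 % for delta. Slow feeding helps, it said, by “keeping it low while the electrophile dissolves”. My beta stood below its figure, and my delta above its figure.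

**The result.** The highest flask was delta, at 31.9 %. Alpha gave 29.3 %, beta 24.9 % and zeta 24.8 %. The forecast's choice held, and its four figures came within tolerance.

**Break-even again.** Delta's mean [nucleophile] over the first minute was 0.00451 M, below the break-even 8.69 mM, and at 15.5 s the target step used nucleophile 1.7 times as fast as self-condensation, with 0.00210 M of self-condensation product standing at 80.0 s. Beta began with nucleophile at 19.0 mM, above that level, and held more self-condensation product than delta at 80.0 s, namely 0.00451 M.

All constants are made up.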